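**Retrosynthetic overview**

- Rings: A = trioxygenated ring, B = para-phenylene, C = ring bearing CH2 and OH, D = meta-phenylene. The last C–C bond made is ring B C-4 (para to the A–O–B oxygen) to the carbinol carbon. It closes the 18-membered ring, the only ring formed (all four arenes are bought), by an enantioselective Ni/Cr-mediated reductive aryl iodide–aldehyde macrocyclisation of an achiral seco compound.
- Enabling feature: the carbinol carbon sits between ring B and the CH2 on ring C (a 1,2-diarylethanol), so it is the adduct of a ring B C-4 metal with the ring C arylacetaldehyde. Ring B carries nothing but its para ether oxygen (clean 4-iodophenyl handle). The ring C CH2CHO is ortho to the C–O–D oxygen (Claisen allyl, then oxidative cleavage). The carbinol is the only stereocentre.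
- Seco compound: A–O–B ether by Chan–Lam coupling with 4-iodophenylboronic acid; A–CH2CH2–D bridge by styrene hydroboration/B-alkyl Suzuki coupling; C–O–D ether by Ullmann coupling with 1-bromo-3-iodobenzene.
- Protection: ring A catechol as diphenylmethylene ketal and ring C phenol as benzyl ether, both removed by one hydrogenolysis after ring closure.

Key step: step 11

Remark: the carbinol is read from the SMILES as (S) (OH > ring B aryl > CH2 > H); small reagents that deliver a protecting group, one carbon or the allyl group are given with SMILES on the reagent line of their step and are not numbered.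

**Route**

Step 1
Reactants: 1 3,4,5-trihydroxybenzaldehyde
Product: 2 7-hydroxy-2,2-diphenyl-1,3-benzodioxole-5-carbaldehyde
Conditions: Ph2CCl2 (1.1 equiv), Ph2O, 175 °C, N2 sweep
Reagents that add atoms: dichlorodiphenylmethane, ClC(Cl)(c1ccccc1)c1ccccc1
Why: Catechol ketalisation with a gem-dichloride; the five-membered dioxole can only bridge two adjacent hydroxyls and both such pairs are equivalent by symmetry, so exactly one phenol should stay free.

Step 2
Reactants: 2 7-hydroxy-2,2-diphenyl-1,3-benzodioxole-5-carbaldehyde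
Product: 3 2,2-diphenyl-7-[(triisopropylsilyl)oxy]-1,3-benzodioxole-5-carbaldehyde
Conditions: TIPSCl, imidazole, DMF, rt
Reagents that add atoms: triisopropylsilyl chloride, CC(C)[Si](Cl)(C(C)C)C(C)C
Why: Phenol silylation masks the O–H that would quench the ylide of step 3 and the borane of step 7; an aryl TIPS ether should survive the aqueous phosphate of step 7.

Step 3
Reactants: 3 2,2-diphenyl-7-[(triisopropylsilyl)oxy]-1,3-benzodioxole-5-carbaldehyde
Product: 4 [(6-ethenyl-2,2-diphenyl-1,3-benzodioxol-4-yl)oxy]triisopropylsilane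
Conditions: Ph3PCH3Br, NaHMDS, THF, 0 °C to rt
Reagents that add atoms: methyltriphenylphosphonium bromide, C[P+](c1ccccc1)(c1ccccc1)c1ccccc1.[Br-]
Why: Wittig methylenation of an aryl aldehyde with a non-stabilised ylide, to which the ketal and the aryl silyl ether are inert.

Step 4
Reactants: 5 2-(benzyloxy)phenol
Product: 6 1-(allyloxy)-2-(benzyloxy)benzene
Conditions: allyl bromide, K2CO3, acetone, reflux
Reagents that add atoms: allyl bromide, C=CCBr
Why: Williamson ether synthesis of a phenoxide with a reactive allylic bromide.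

Step 5
Reactants: 6 1-(allyloxy)-2-(benzyloxy)benzene
Product: 7 2-allyl-6-(benzyloxy)phenol
Conditions: N,N-diethylaniline, 195 °C
Reagents that add atoms: none
Why: Aromatic Claisen rearrangement ([3,3]-sigmatropic shift, then tautomerisation) should place the allyl group at the only free ortho position, giving the 1-CH2/2-O/3-O pattern of ring C.

Step 6
Reactants: 7 2-allyl-6-(benzyloxy)phenol, 8 1-bromo-3-iodobenzene
Product: 9 1-allyl-3-(benzyloxy)-2-(3-bromophenoxy)benzene
Conditions: CuI (10 mol %), picolinic acid (20 mol %), K3PO4, DMSO, 90 °C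
Reagents that add atoms: none
Why: Cu-catalysed Ullmann-type diaryl ether synthesis with a ligand suited to doubly ortho-substituted phenols, selective for C–I over C–Br; phosphate should be too weak a base to move the allyl double bond into conjugation.

Step 7
Reactants: 4 [(6-ethenyl-2,2-diphenyl-1,3-benzodioxol-4-yl)oxy]triisopropylsilane, 9 1-allyl-3-(benzyloxy)-2-(3-bromophenoxy)benzene
Product: 11 {[6-(2-{3-[2-allyl-6-(benzyloxy)phenoxy]phenyl}ethyl)-2,2-diphenyl-1,3-benzodioxol-4-yl]oxy}triisopropylsilane, via B-alkyl-9-BBN borane 10 (not isolated)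
Conditions: 9-BBN (0.95 equiv relative to 4), THF, 0 °C to rt; then 3 M aq K3PO4, 9, PdCl2(dppf) (5 mol %), DMF, 60 °C
Reagents that add atoms: 9-borabicyclo[3.3.1]nonane, [BH]1C2CCCC1CCC2 (its boron stays only in 10; 11 keeps just the hydrogen)
Why: Anti-Markovnikov hydroboration of the styrene followed by B-alkyl Suzuki–Miyaura coupling with the aryl bromide; all B–H is consumed by the slight excess of 4 and quenched by aqueous base before the allyl-bearing 9 is added, so the allyl group should not be hydroborated.

Step 8
Reactants: 11 {[6-(2-{3-[2-allyl-6-(benzyloxy)phenoxy]phenyl}ethyl)-2,2-diphenyl-1,3-benzodioxol-4-yl]oxy}triisopropylsilane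
Product: 12 6-(2-{3-[2-allyl-6-(benzyloxy)phenoxy]phenyl}ethyl)-2,2-diphenyl-1,3-benzodioxol-4-ol
Conditions: TBAF, AcOH (1:1), THF, 0 °C to rt
Reagents that add atoms: none
Why: Fluoride-mediated desilylation of an aryl silyl ether; the acetic acid buffer keeps the ketal, benzyl ether and allyl group untouched.

Step 9
Reactants: 12 6-(2-{3-[2-allyl-6-(benzyloxy)phenoxy]phenyl}ethyl)-2,2-diphenyl-1,3-benzodioxol-4-ol, 13 4-iodophenylboronic acid
Product: 14 6-(2-{3-[2-allyl-6-(benzyloxy)phenoxy]phenyl}ethyl)-4-(4-iodophenoxy)-2,2-diphenyl-1,3-benzodioxole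
Conditions: Cu(OAc)2 (2 equiv), pyridine, 4 Å MS, CH2Cl2, rt
Reagents that add atoms: none
Why: Chan–Lam–Evans oxidative C–O coupling of a phenol with an arylboronic acid at room temperature; Cu(II) does not activate the C–I bond, so the iodide should arrive intact and para to the new ether oxygen.

Step 10
Reactants: 14 6-(2-{3-[2-allyl-6-(benzyloxy)phenoxy]phenyl}ethyl)-4-(4-iodophenoxy)-2,2-diphenyl-1,3-benzodioxole
Product: 16 {3-(benzyloxy)-2-[3-(2-{7-(4-iodophenoxy)-2,2-diphenyl-1,3-benzodioxol-5-yl}ethyl)phenoxy]phenyl}acetaldehyde, via vicinal diol 15 (not isolated)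
Conditions: OsO4 (2 mol %), NaIO4 (4 equiv), 2,6-lutidine, dioxane/H2O, rt; used at once
Reagents that add atoms: osmium tetroxide, O=[Os](=O)(=O)=O; sodium periodate, [Na+].[O-]I(=O)(=O)=O
Why: Lemieux–Johnson oxidative cleavage (catalytic dihydroxylation, then periodate glycol cleavage) of the terminal alkene; no free phenol is present and lutidine suppresses over-oxidation of the arylacetaldehyde.

Step 11
Reactants: 16 {3-(benzyloxy)-2-[3-(2-{7-(4-iodophenoxy)-2,2-diphenyl-1,3-benzodioxol-5-yl}ethyl)phenoxy]phenyl}acetaldehyde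
Product: 18 (S)-macrocyclic carbinol (18-membered ring of the target; ring A catechol as diphenylmethylene ketal, ring C phenol as benzyl ether), via arylchromium(III) species 17 (not isolated)
Conditions: CrCl2 (8 equiv), chiral oxazoline–sulfonamide ligand L* (8.8 equiv; one antipode of N-[2-(4-isopropyl-4,5-dihydrooxazol-2-yl)-6-methylphenyl]methanesulfonamide, chosen for Re-face delivery), Et3N (8.8 equiv), THF, rt; then NiCl2(2,9-dimethylphenanthroline) (0.2 equiv), 16 added by syringe pump over 12 h (2 mM final), rt; aq ethylenediamine work-up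
Reagents that add atoms: chromium(II) chloride, Cl[Cr]Cl (the metal is carried only in intermediate 17)
Why: Proposed new method: Ni(0) inserts into the only C–I bond (ring B, para to the A–O–B oxygen), the aryl group is passed to Cr(III) bearing the chiral ligand, and this non-basic arylchromium(III) adds to the tethered arylacetaldehyde, so two electrophilic carbons are joined through reductive polarity reversal of the aryl iodide. The closest known reaction types are Nozaki–Hiyama–Kishi macrocyclisations of alkenyl iodide–aldehydes, Ni/Cr additions of aryl iodides to aldehydes, and ligand-controlled asymmetric Ni/Cr couplings of alkenyl halides; an enantioselective macrocyclising aryl version has not been shown. The 18-membered ring closes in an 18-exo-trig mode (the carbonyl oxygen stays outside the ring), helped by pseudo-high dilution and by four rigid arene panels and two bent diaryl ether hinges that leave only nine rotatable bonds in the chain. The carbinol stereocentre is set under reagent control by the chiral ligand on chromium, aryl delivery to the Re face of the aldehyde giving the (S) alcohol; 16 is achiral, so no substrate bias opposes the ligand. The step needs carbonyl addition to win over enolisation, aldol reaction and protodeiodination, which the low basicity of organochromium(III) and the absence of any other halide or carbonyl in 16 should secure, and it needs ring closure to win over oligomerisation, which slow addition should secure.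

Step 12
Reactants: 18 (S)-macrocyclic carbinol (ketal and benzyl ether protected)
Product: 19 CNP0356934.1, (S)-configured 18-membered bis(bibenzyl) macrocycle
Conditions: H2 (1 atm), 10% Pd/C, THF/MeOH, rt, stopped at full conversion
Reagents that add atoms: none
Why: Catalytic hydrogenolysis cleaves the aryl benzyl ether and the diphenylmethylene ketal (benzylic C–O bonds to phenolic oxygen) faster than the secondary benzylic C–OH under neutral conditions, as in phenol debenzylations of 1-aryl-ethanol-type compounds; the stereocentre is not touched.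

**Compound list**

1 | 3,4,5-trihydroxybenzaldehyde | O=Cc1cc(O)c(O)c(O)c1 | starting material
2 | 7-hydroxy-2,2-diphenyl-1,3-benzodioxole-5-carbaldehyde | O=Cc1cc(O)c2OC(c3ccccc3)(c3ccccc3)Oc2c1 | intermediate
3 | 2,2-diphenyl-7-[(triisopropylsilyl)oxy]-1,3-benzodioxole-5-carbaldehyde | O=Cc1cc(O[Si](C(C)C)(C(C)C)C(C)C)c2OC(c3ccccc3)(c3ccccc3)Oc2c1 | intermediate
4 | [(6-ethenyl-2,2-diphenyl-1,3-benzodioxol-4-yl)oxy]triisopropylsilane | C=Cc1cc(O[Si](C(C)C)(C(C)C)C(C)C)c2OC(c3ccccc3)(c3ccccc3)Oc2c1 | intermediate
5 | 2-(benzyloxy)phenol | Oc1ccccc1OCc1ccccc1 | starting material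
6 | 1-(allyloxy)-2-(benzyloxy)benzene | C=CCOc1ccccc1OCc1ccccc1 | intermediate
7 | 2-allyl-6-(benzyloxy)phenol | C=CCc1cccc(OCc2ccccc2)c1O | intermediate
8 | 1-bromo-3-iodobenzene | Brc1cccc(I)c1 | starting material
9 | 1-allyl-3-(benzyloxy)-2-(3-bromophenoxy)benzene | C=CCc1cccc(OCc2ccccc2)c1Oc1cccc(Br)c1 | intermediate
10 | 9-{2-[2,2-diphenyl-7-(triisopropylsilyloxy)-1,3-benzodioxol-5-yl]ethyl}-9-borabicyclo[3.3.1]nonane (not isolated) | CC(C)[Si](C(C)C)(C(C)C)Oc1cc(CCB2C3CCCC2CCC3)cc2OC(c3ccccc3)(c3ccccc3)Oc12 | intermediate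
11 | {[6-(2-{3-[2-allyl-6-(benzyloxy)phenoxy]phenyl}ethyl)-2,2-diphenyl-1,3-benzodioxol-4-yl]oxy}triisopropylsilane | C=CCc1cccc(OCc2ccccc2)c1Oc1cccc(CCc2cc(O[Si](C(C)C)(C(C)C)C(C)C)c3OC(c4ccccc4)(c4ccccc4)Oc3c2)c1 | intermediate
12 | 6-(2-{3-[2-allyl-6-(benzyloxy)phenoxy]phenyl}ethyl)-2,2-diphenyl-1,3-benzodioxol-4-ol | C=CCc1cccc(OCc2ccccc2)c1Oc1cccc(CCc2cc(O)c3OC(c4ccccc4)(c4ccccc4)Oc3c2)c1 | intermediate
13 | 4-iodophenylboronic acid | OB(O)c1ccc(I)cc1 | starting material
14 | 6-(2-{3-[2-allyl-6-(benzyloxy)phenoxy]phenyl}ethyl)-4-(4-iodophenoxy)-2,2-diphenyl-1,3-benzodioxole | C=CCc1cccc(OCc2ccccc2)c1Oc1cccc(CCc2cc(Oc3ccc(I)cc3)c3OC(c4ccccc4)(c4ccccc4)Oc3c2)c1 | intermediate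
15 | 3-{3-(benzyloxy)-2-[3-(2-{7-(4-iodophenoxy)-2,2-diphenyl-1,3-benzodioxol-5-yl}ethyl)phenoxy]phenyl}propane-1,2-diol, racemic (not isolated) | OCC(O)Cc1cccc(OCc2ccccc2)c1Oc1cccc(CCc2cc(Oc3ccc(I)cc3)c3OC(c4ccccc4)(c4ccccc4)Oc3c2)c1 | intermediate
16 | {3-(benzyloxy)-2-[3-(2-{7-(4-iodophenoxy)-2,2-diphenyl-1,3-benzodioxol-5-yl}ethyl)phenoxy]phenyl}acetaldehyde | O=CCc1cccc(OCc2ccccc2)c1Oc1cccc(CCc2cc(Oc3ccc(I)cc3)c3OC(c4ccccc4)(c4ccccc4)Oc3c2)c1 | intermediate
17 | arylchromium(III) dichloride from 16 (C–I replaced by C–Cr; ligand L* omitted; not isolated) | O=CCc1cccc(OCc2ccccc2)c1Oc1cccc(CCc2cc(Oc3ccc([Cr](Cl)Cl)cc3)c3OC(c4ccccc4)(c4ccccc4)Oc3c2)c1 | intermediate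
18 | (S)-macrocyclic carbinol: target ring system with ring A catechol as diphenylmethylene ketal and ring C phenol as benzyl ether | O1c2cc3cc(c2OC1(c1ccccc1)c1ccccc1)Oc1ccc(cc1)[C@@H](O)Cc1cccc(OCc2ccccc2)c1Oc1cccc(c1)CC3 | intermediate
19 | CNP0356934.1, (S)-configured macrocyclic bis(bibenzyl) | Oc1cc2cc(c1O)Oc1ccc(cc1)[C@@H](O)Cc1cccc(O)c1Oc1cccc(c1)CC2 | target

**Totals and risks**

Total step count: 12. Longest linear sequence: 9 steps (steps 1–3 and 7–12; the branch through steps 4–6 and 7–12 is equally long).

Steps most likely to fail: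

1. Step 11 (Proposed new method). The chain may oligomerise instead of closing, the arylmetal may be protonated before it reaches the carbonyl, or the ligand may discriminate poorly between the aldehyde faces. Fallback, known chemistry, from 16: the same bond is closed without asymmetric induction by a ligand-free Ni/Cr-mediated coupling (CrCl2, cat. NiCl2, DMSO/THF, high dilution) to give the racemic macrocyclic carbinol F1. Dess–Martin oxidation then gives the macrocyclic aryl benzyl ketone F2. Asymmetric transfer hydrogenation of this deoxybenzoin-type ketone (RuCl[(S,S)-TsDPEN](p-cymene), HCO2H/Et3N; catalyst antipode chosen by analogy with acetophenone, where the aryl group on the carbonyl directs hydride delivery) should return the (S) alcohol 18, where the route is rejoined.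

2. Step 12. The benzylic C–OH bond may be hydrogenolysed alongside the protecting groups, or the reaction may stall at partly deprotected material. Fallback from 14, avoiding hydrogenolysis altogether: BCl3 with pentamethylbenzene (CH2Cl2, −78 to 0 °C, aqueous work-up) removes the benzyl ether and the ketal to give the iodo triol F3. Ac2O/pyridine gives the triacetate F4, and OsO4/NaIO4 as in step 10 gives the aldehyde triacetate F5. Ring closure as in step 11 (or through its fallback) gives the (S)-macrocyclic triacetate F6. K2CO3 in MeOH at 0 °C under N2 then removes the three acetates without acid or hydrogen and arrives at 19.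

3. Step 6. C–O coupling at the doubly ortho-substituted phenol may be slow, hot base may move the allyl double bond into conjugation, and some coupling may occur at C–Br. Fallback from 7, metal-free at room temperature: 8 is converted with mCPBA, TsOH and 1,3,5-trimethoxybenzene into (3-bromophenyl)(2,4,6-trimethoxyphenyl)iodonium tosylate F7. The potassium phenoxide of 7 (K2CO3 or t-BuOK, THF, rt) is then arylated by F7, the electron-rich trimethoxyphenyl group acting as the non-transferred ligand, which should give 9 and rejoin the route.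

**Further compounds**

F1 | step 11 | racemic macrocyclic carbinol (racemate of 18) | O1c2cc3cc(c2OC1(c1ccccc1)c1ccccc1)Oc1ccc(cc1)C(O)Cc1cccc(OCc2ccccc2)c1Oc1cccc(c1)CC3
F2 | step 11 | macrocyclic aryl benzyl ketone (ketal and benzyl ether protected) | O1c2cc3cc(c2OC1(c1ccccc1)c1ccccc1)Oc1ccc(cc1)C(=O)Cc1cccc(OCc2ccccc2)c1Oc1cccc(c1)CC3
F3 | step 12 | 5-{2-[3-(2-allyl-6-hydroxyphenoxy)phenyl]ethyl}-3-(4-iodophenoxy)benzene-1,2-diol | C=CCc1cccc(O)c1Oc1cccc(CCc2cc(O)c(O)c(Oc3ccc(I)cc3)c2)c1
F4 | step 12 | triacetate of F3 | C=CCc1cccc(OC(C)=O)c1Oc1cccc(CCc2cc(OC(C)=O)c(OC(C)=O)c(Oc3ccc(I)cc3)c2)c1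
F5 | step 12 | arylacetaldehyde triacetate (seco iodide–aldehyde) | O=CCc1cccc(OC(C)=O)c1Oc1cccc(CCc2cc(OC(C)=O)c(OC(C)=O)c(Oc3ccc(I)cc3)c2)c1
F6 | step 12 | (S)-macrocyclic carbinol triacetate | CC(=O)Oc1cc2cc(c1OC(C)=O)Oc1ccc(cc1)[C@@H](O)Cc1cccc(OC(C)=O)c1Oc1cccc(c1)CC2
F7 | step 6 | (3-bromophenyl)(2,4,6-trimethoxyphenyl)iodonium tosylate | COc1cc(OC)c([I+]c2cccc(Br)c2)c(OC)c1.Cc1ccc(cc1)S([O-])(=O)=O
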